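Compound numbers are fixed by the steps below and used throughout. Positions follow cembrane numbering: C1–C14 is the ring, C15 the lactone methine, C16 the carboxyl carbon, C17 the methyl on C15, C18 the methyl on C4, C19 the methylene carbon on C8, C20 the methyl on C12.

## Analysis of the target

Target 32 is a cembranolide. Its 14-membered carbocycle C1–C14 is bridged from C1 to C3 by a δ-lactone (C15, C16 and the ring oxygen on C3). It carries a trans trisubstituted epoxide at C11–C12, an exocyclic methylene on C8, a secondary allylic alcohol at C7 and a tertiary methyl carbinol at C4. The seven stereocentres are 1R, 3R, 4S, 7R, 11S, 12S and 15S. They fall into three groups that cannot pass configuration to one another through the flexible ring: the cluster C15–C1/C3–C4, the isolated C7, and the epoxide pair. In the lactone chair the C15 methyl, the C1–C14 bond and the C3–C4 bond are all equatorial, so C15 is the thermodynamically preferred epimer. The oxygens on C3 and C4 are cis on the macrocycle (erythro). The epoxide is sensitive to acid and to transannular attack by the nearby hydroxyls, the lactone to aqueous base, and the epoxide also to oxophilic low-valent metals. The difficulty is to close a 14-membered ring around remote stereocentres that need reagent control while two adjacent oxygenated centres are set. The strategy rests on C3 and C4: they form a vicinal diol inside the carbocycle, so the C3–C4 bond is a pinacol bond and ring and diol can arise together from an acyclic C3 aldehyde/C4 methyl ketone.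

## Retrosynthetic reasoning

**32 to 30.** The C7 silyl ether of 31 is removed last. The lactone C16–O bond of 31 is cut to the C3 hydroxyl and the C16 methyl ester of diol 30. The C3 oxygen is 1,5 to the ester, so the forward step is a six-membered transesterification that needs only mild base and keeps acid away from the epoxide.

**30 to 29 (key disconnection).** The C3–C4 bond of 30 is cut to the aldehyde and methyl ketone of seco compound 29. No other ring bond returns two oxygen functions and the ring in a single step, and every stereocentre outside C3/C4 can be installed beforehand in acyclic material. The forward reaction is a reductive coupling by a divalent samarium reductant at high dilution. It must leave the epoxide, the ester and the allylic silyl ether untouched and give the cis 3,4-diol in the correct sense relative to C1.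

**29 to 27.** The aldehyde of 29 is traced to the primary triethylsilyl ether of 28, which can be oxidised directly and so never passes through a free δ-hydroxy ester. The epoxide of 28 comes from the E C11=C12 alkene of 27 by a chiral dioxirane. The trisubstituted alkene is the most electron-rich one present, so reagent control can set 11S,12S without help from the distant centres.

**27 to 23 and 25.** The C7–C8 bond is cut between the bromoalkene 23 and keto aldehyde 25 (one oxidation from 24). A chromium-mediated alkenyl addition tolerates the ketone of 25 and the ester of 23, so no protecting group is needed at C4, and a chiral ligand on chromium sets the isolated C7 centre. The allylic alcohol 26 is then silylated to 27.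

**23 to 18.** The ester and the silyloxyethyl arm of 23 are the opened form of the trans lactone 20. The two CH2 arms at C1 are too alike for an acyclic enolate to distinguish, but in the six-membered lactone 18 the C1 side chain blocks one face. C-methylation of its enolate therefore sets C15 trans to the C1 arm. Lactone 20 is reopened through carboxylate 21 to hydroxy ester 22.

**18 to 13 and 14.** The C1–C15 bond is cut to the enal 13 and malonate 14. An iminium-catalysed conjugate addition sets C1 and delivers C3 at the aldehyde oxidation level. Reduction and lactonisation (15 to 17 via 16) and loss of the extra ester give 18. A monoterpene cyclohexene from the chiral pool would supply C1 with its three arms in one cleavage. It was set aside because hydroboration of its isopropenyl group cannot control C15 and olefination of the resulting methyl ketone cannot control the C11=C12 geometry.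

**13 to 7 and 8.** The C1=C2 bond of 13 comes from aldehyde 11 and the two-carbon ylide 12. Ester 10, the precursor of 11, is cut at C13–C14 by an orthoester Claisen transform to allylic alcohol 7 and orthoester 8. This is where the E geometry of C11=C12 is fixed, in acyclic material and by a chair transition state.

**7 to 1, 2 and 6.** Alcohol 7 is the adduct of Grignard reagent 6 (C12, C13, C20) and aldehyde 5. Aldehyde 5 comes from ester 4, the product of alkylating the enolate 3 of acetate 1 (C10, C11) with dibromide 2 (C8, C9, C19). The vinylic bromine of 2 is carried unchanged to the chromium coupling.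

## Alternatives that were turned down

**Alternative 1:** The C1–C2 bond is cut inside a 16-membered macrolactone A1, in which C2 is an iodomethyl branch on C3 and C1=C15 is a 2-methyl enoate. In the forward step Bu3SnH generates the primary C2 radical, which adds across the ring to C1 (6-endo with respect to the new lactone). The C15 radical then takes hydrogen from the stannane, and the δ-lactone and the 14-membered carbocycle form together as A2 (identical with 31).
- For: two rings arise in one step, the large ring is made by a dependable macrolactonisation, and the 3,4-diol can be set earlier in open-chain material by reagent control. On that last point this plan is stronger than the chosen one.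
- Against: the radical precursor is an iodide flanked by an acyloxy carbon and a tertiary carbinol, so it is prone to epoxide formation and acyl shift. The addition needs the ester in its disfavoured s-cis form, and the macrolide holds the ester s-trans, away from C1. C1 is created with no control element other than ring conformation; C15 at least can be equilibrated.
- Comparison: the chosen route settles C1 and C15 early by catalyst and substrate control and uses no tin. Its open stereochemical question sits at C3/C4, where an error at C3 can be repaired by oxidation and reduction.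

**Alternative 2:** The C12–C13 bond is cut in a seco compound A3 that already holds the lactone, the tertiary carbinol, a 7,8-epoxide, an (E)-alkenyl iodide at C12 and a vinyl group on C1. In the forward step 9-BBN hydroborates the vinyl group and [1,1'-bis(diphenylphosphino)ferrocene]palladium dichloride (divalent palladium precatalyst) with Cs2CO3 couples the C13 borane with the iodide to give macrocycle A4.
- For: the alkene geometry is carried in from the iodide, and the ring closure creates no stereocentre. It is therefore more predictable than a pinacol closure, and on that point it is the stronger plan.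
- Against: A4 is not yet at the target's oxidation pattern. The 7,8-epoxide must be isomerised regioselectively to the C7 alcohol with the exocyclic C8 methylene. C11=C12 must then be epoxidised on one face inside the macrocycle, in competition with an allylic alcohol that directs oxidants to the wrong alkene. The aqueous carbonate of the coupling also threatens the δ-lactone.
- Comparison: this plan moves two selectivity problems behind the macrocyclisation, where material is scarcest. The chosen plan fixes C7, C11 and C12 before ring closure and forms the ring together with the diol, so only two steps follow.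

**Alternative 3:** The C9–C10 bond is cut in a seco compound A5 that carries a β-keto sulfone (C8 ketone, C9 sulfone) and a tertiary allylic methyl carbonate at C12. In the forward step Pd(PPh3)4 (zerovalent palladium) ionises the carbonate and the stabilised C9 carbanion attacks the unsubstituted allyl terminus C10. This forms the ring and the C11=C12 alkene of A6.
- For: the two halves are joined convergently, the nucleophile is soft, the conditions are nearly neutral, and allylic alkylation is a proven way to close 14-membered rings. In convergence it is ahead of the chosen, largely linear route.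
- Against: the geometry of the trisubstituted alkene is decided during ring closure by equilibrating π-allyl isomers and is not guaranteed. A6 still needs reductive desulfonylation next to a ketone, methylenation of a hindered α-silyloxy ketone with C7 at risk of epimerisation, and a face-selective epoxidation within the ring.
- Comparison: three delicate operations follow the macrocyclisation, against two simple ones in the chosen plan. The chosen plan fixes the alkene geometry by a Claisen rearrangement and the epoxide configuration by a chiral dioxirane before the ring exists.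

Key step: step 18

Remark (assumption on the chemistry): for step 14 the antipode of the sulfonamide ligand is taken to be the one that directs Si-face addition to the aldehyde (7R); which antipode that is has to be confirmed on a small sample.

## Route

**Step 1**
Reactants: 1 tert-butyl acetate; 2 2,3-dibromoprop-1-ene
Product: 4 tert-butyl 4-bromopent-4-enoate, via lithium enolate of tert-butyl acetate 3 (not isolated)
Conditions: LiN(i-Pr)2 (LDA), THF, −78 °C; then 2, −78 → −20 °C
Reagents that add atoms: none
Why: Enolate alkylation (SN2): the ester enolate displaces the allylic bromide of 2 while the vinylic bromide is inert, which joins C9 to C10 and leaves the C8 bromoalkene as the later coupling handle; no stereocentre is formed.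

**Step 2**
Reactants: 4 tert-butyl 4-bromopent-4-enoate
Product: 5 4-bromopent-4-enal
Conditions: i-Bu2AlH, CH2Cl2, −78 °C
Reagents that add atoms: none
Why: Partial reduction of an ester: the tetrahedral aluminium hemiacetal is stable at −78 °C and releases the aldehyde only on work-up; the bromoalkene is untouched.

**Step 3**
Reactants: 5 4-bromopent-4-enal; 6 isopropenylmagnesium bromide
Product: 7 6-bromo-2-methylhepta-1,6-dien-3-ol (racemic)
Conditions: THF, −78 → 0 °C; aq. NH4Cl
Reagents that add atoms: none
Why: Grignard 1,2-addition to the aldehyde; the carbinol centre (C11) is racemic, which does not matter because it is destroyed in step 4.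

**Step 4**
Reactants: 7 6-bromo-2-methylhepta-1,6-dien-3-ol; 8 triethyl orthoacetate
Product: 10 ethyl (4E)-8-bromo-4-methylnona-4,8-dienoate, via mixed ketene acetal 9 (not isolated)
Conditions: EtCO2H (cat.), neat 8, 140 °C, EtOH distilled off
Reagents that add atoms: none
Why: Johnson–Claisen orthoester rearrangement: acid-catalysed exchange gives ketene acetal 9, whose chair [3,3] shift with the C10 chain equatorial forms C13–C14 and the C11=C12 alkene with the high E selectivity typical of 2-methylallyl carbinols; the remote bromoalkene is a spectator.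

**Step 5**
Reactants: 10 ethyl (4E)-8-bromo-4-methylnona-4,8-dienoate
Product: 11 (4E)-8-bromo-4-methylnona-4,8-dienal
Conditions: i-Bu2AlH, toluene, −78 °C
Reagents that add atoms: none
Why: Partial reduction of the ethyl ester to the aldehyde (C1) through the cold-stable aluminium hemiacetal; neither alkene reacts.

**Step 6**
Reactants: 11 (4E)-8-bromo-4-methylnona-4,8-dienal; 12 (triphenylphosphoranylidene)acetaldehyde
Product: 13 (2E,6E)-10-bromo-6-methylundeca-2,6,10-trienal
Conditions: toluene, 80 °C
Reagents that add atoms: none
Why: Wittig olefination with a stabilised ylide gives the (E)-enal and adds C2 and C3; a second homologation is slow because the conjugated product is less electrophilic than 11.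

**Step 7**
Reactants: 13 (2E,6E)-10-bromo-6-methylundeca-2,6,10-trienal; 14 dimethyl malonate
Product: 15 dimethyl 2-[(3R,6E)-10-bromo-6-methyl-1-oxoundeca-6,10-dien-3-yl]propanedioate
Conditions: (S)-2-{bis[3,5-bis(trifluoromethyl)phenyl][(trimethylsilyl)oxy]methyl}pyrrolidine (10 mol %), PhCO2H (10 mol %), EtOH, 0 °C
Reagents that add atoms: none
Why: Iminium-catalysed asymmetric Michael addition: the amine forms the s-trans (E)-iminium ion of 13, its diaryl(silyloxy)methyl group blocks one face, and the malonate adds to the open face of C1, which on the accepted shielding model gives 1R with the (S) catalyst (3R in the chain numbering of 15); hydrolysis of the enamine returns the aldehyde.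

**Step 8**
Reactants: 15 dimethyl 2-[(3R,6E)-10-bromo-6-methyl-1-oxoundeca-6,10-dien-3-yl]propanedioate
Product: 17 methyl (4R)-4-[(3E)-7-bromo-3-methylocta-3,7-dien-1-yl]-2-oxooxane-3-carboxylate (both C3 epimers), via hydroxy diester 16 (not isolated)
Conditions: NaBH4, MeOH, 0 °C; then TsOH·H2O (cat.), CH2Cl2, rt
Reagents that add atoms: none
Why: Borohydride reduces only the aldehyde, and the C3 hydroxyl of 16 then closes onto one malonate ester under acid catalysis (six-membered lactonisation); the ester-bearing carbon is a mixture that is removed in step 9.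

**Step 9**
Reactants: 17 methyl (4R)-4-[(3E)-7-bromo-3-methylocta-3,7-dien-1-yl]-2-oxooxane-3-carboxylate
Product: 18 (4R)-4-[(3E)-7-bromo-3-methylocta-3,7-dien-1-yl]oxan-2-one
Conditions: LiCl, H2O, DMSO, 150 °C
Reagents that add atoms: none
Why: Krapcho dealkoxycarbonylation: chloride demethylates the exocyclic ester (SN2 at methyl, faster than attack at the ring CH2–O), the carboxylate loses CO2 and the enolate is protonated by water; C1 is not involved.

**Step 10**
Reactants: 18 (4R)-4-[(3E)-7-bromo-3-methylocta-3,7-dien-1-yl]oxan-2-one
Product: 20 (3S,4R)-4-[(3E)-7-bromo-3-methylocta-3,7-dien-1-yl]-3-methyloxan-2-one, via lactone lithium enolate 19 (not isolated)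
Conditions: LiN(i-Pr)2 (LDA, 1.05 equiv), THF, −78 °C; then MeI, −78 → −40 °C
Reagents that add atoms: iodomethane, CI
Why: Alkylation of a 4-substituted δ-lactone enolate: enolate 19 is methylated on the face opposite the C1 side chain, which sets 15S trans to the C1 arm; one equivalent of base at −78 °C is consumed by the lactone and leaves the bromoalkene intact.

**Step 11**
Reactants: 20 (3S,4R)-4-[(3E)-7-bromo-3-methylocta-3,7-dien-1-yl]-3-methyloxan-2-one
Product: 22 methyl (2S,3R,6E)-10-bromo-3-(2-hydroxyethyl)-2,6-dimethylundeca-6,10-dienoate, via potassium carboxylate 21 (not isolated)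
Conditions: KOH, MeOH/H2O, rt; evaporate; then MeI, DMF, rt
Reagents that add atoms: potassium hydroxide, [K+].[OH-]; iodomethane, CI
Why: Saponification of the δ-lactone (hydroxide attack is far faster than enolisation, so C15 is kept) gives carboxylate 21, which is O-methylated by SN2 under neutral conditions in which the δ-hydroxy ester does not re-close; the product is silylated without delay.

**Step 12**
Reactants: 22 methyl (2S,3R,6E)-10-bromo-3-(2-hydroxyethyl)-2,6-dimethylundeca-6,10-dienoate
Product: 23 methyl (2S,3R,6E)-10-bromo-2,6-dimethyl-3-{2-[(triethylsilyl)oxy]ethyl}undeca-6,10-dienoate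
Conditions: Et3SiCl, imidazole, CH2Cl2, 0 °C
Reagents that add atoms: chlorotriethylsilane, CC[Si](Cl)(CC)CC
Why: Silylation of the primary alcohol; the triethylsilyl ether blocks relactonisation in the basic steps that follow and is the group that step 17 converts directly into the aldehyde.

**Step 13**
Reactants: 24 5-hydroxypentan-2-one
Product: 25 4-oxopentanal
Conditions: 2,2,6,6-tetramethylpiperidin-1-oxyl (TEMPO, cat.), PhI(OAc)2, CH2Cl2, rt
Reagents that add atoms: none
Why: Nitroxyl-catalysed oxidation of the primary alcohol (open form of the hydroxy ketone) stops at the aldehyde and leaves the ketone alone; 25 is used freshly prepared.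

**Step 14**
Reactants: 23 methyl (2S,3R,6E)-10-bromo-2,6-dimethyl-3-{2-[(triethylsilyl)oxy]ethyl}undeca-6,10-dienoate; 25 4-oxopentanal
Product: 26 methyl (2S,3R,6E,11R)-11-hydroxy-2,6-dimethyl-10-methylidene-14-oxo-3-{2-[(triethylsilyl)oxy]ethyl}pentadec-6-enoate
Conditions: CrCl2, N-[2-(4-tert-butyl-4,5-dihydro-1,3-oxazol-2-yl)-6-methylphenyl]methanesulfonamide (single antipode), Et3N, THF, rt; then NiCl2 (cat.), 23, 25, rt
Reagents that add atoms: none
Why: Nozaki–Hiyama–Kishi coupling: zerovalent nickel inserts into the C8–Br bond and transmetalation gives an alkenylchromium species (trivalent chromium) that adds to the aldehyde of 25 but not to its ketone, the ester or the silyl ether, forming C7–C8; the chiral sulfonamide on chromium is chosen to direct Si-face addition, which gives 7R by reagent control alone.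

**Step 15**
Reactants: 26 methyl (2S,3R,6E,11R)-11-hydroxy-2,6-dimethyl-10-methylidene-14-oxo-3-{2-[(triethylsilyl)oxy]ethyl}pentadec-6-enoate
Product: 27 methyl (2S,3R,6E,11R)-11-[(tert-butyldimethylsilyl)oxy]-2,6-dimethyl-10-methylidene-14-oxo-3-{2-[(triethylsilyl)oxy]ethyl}pentadec-6-enoate
Conditions: t-BuMe2SiCl, imidazole, DMF, rt
Reagents that add atoms: tert-butyldimethylsilyl chloride, CC(C)(C)[Si](C)(C)Cl
Why: Silylation of the secondary allylic alcohol in its open hydroxy ketone form (the cyclic hemiketal has only an unreactive tertiary hydroxyl and drains into the product); imidazole does not enolise the methyl ketone.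

**Step 16**
Reactants: 27 methyl (2S,3R,6E,11R)-11-[(tert-butyldimethylsilyl)oxy]-2,6-dimethyl-10-methylidene-14-oxo-3-{2-[(triethylsilyl)oxy]ethyl}pentadec-6-enoate
Product: 28 methyl (2S,3R)-5-{(2S,3S)-3-[(4R)-4-[(tert-butyldimethylsilyl)oxy]-3-methylidene-7-oxooctyl]-2-methyloxiran-2-yl}-2-methyl-3-{2-[(triethylsilyl)oxy]ethyl}pentanoate
Conditions: 1,2:4,5-di-O-isopropylidene-β-L-erythro-2,3-hexodiulo-2,6-pyranose (30 mol %), Oxone (2KHSO5·KHSO4·K2SO4), K2CO3, Bu4NHSO4, MeCN/CH2(OMe)2, aq. Na2B4O7 buffer (pH 10.5), 0 °C
Reagents that add atoms: potassium peroxymonosulfate (oxidant of Oxone), [K+].[O-]S(=O)(=O)OO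
Why: Shi asymmetric epoxidation: the chiral dioxirane transfers oxygen through a spiro transition state to the electron-rich E-trisubstituted C11=C12 alkene, while the shielded 1,1-disubstituted C8 methylene reacts far more slowly; the L-fructose-derived ketone is the antipode of the one that gives R,R epoxides from such alkenes and so delivers 11S,12S, and the open-chain ester and both silyl ethers tolerate pH 10.5 at 0 °C.

**Step 17**
Reactants: 28 methyl (2S,3R)-5-{(2S,3S)-3-[(4R)-4-[(tert-butyldimethylsilyl)oxy]-3-methylidene-7-oxooctyl]-2-methyloxiran-2-yl}-2-methyl-3-{2-[(triethylsilyl)oxy]ethyl}pentanoate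
Product: 29 methyl (2S,3R)-5-{(2S,3S)-3-[(4R)-4-[(tert-butyldimethylsilyl)oxy]-3-methylidene-7-oxooctyl]-2-methyloxiran-2-yl}-2-methyl-3-(2-oxoethyl)pentanoate
Conditions: (COCl)2, DMSO, CH2Cl2, −78 → −40 °C; then Et3N, −78 → 0 °C
Reagents that add atoms: none
Why: Swern oxidation applied directly to a primary triethylsilyl ether: the chlorosulfonium salt cleaves the primary Si–O bond (the secondary tert-butyldimethylsilyl ether is inert) and the alkoxysulfonium ion collapses to the aldehyde on addition of base; the cold non-aqueous conditions avoid a free δ-hydroxy ester and keep acid from the epoxide.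

**Step 18**
Reactants: 29 methyl (2S,3R)-5-{(2S,3S)-3-[(4R)-4-[(tert-butyldimethylsilyl)oxy]-3-methylidene-7-oxooctyl]-2-methyloxiran-2-yl}-2-methyl-3-(2-oxoethyl)pentanoate
Product: 30 methyl (2S)-2-[(1R,3R,4S,7R,11S,12S)-7-[(tert-butyldimethylsilyl)oxy]-11,12-epoxy-3,4-dihydroxy-4,12-dimethyl-8-methylidenecyclotetradecyl]propanoate (ring numbered as in cembranes)
Conditions: SmI2 (0.1 M in THF, 4 equiv), slow addition of 29 (final 2 mM), THF, rt; aq. NaHCO3
Reagents that add atoms: none
Why: Ketone–aldehyde pinacol coupling: electron transfer from divalent samarium to the C3 aldehyde, the more easily reduced carbonyl, gives a samarium-bound ketyl that attacks the C4 ketone held on the same oxophilic trivalent samarium centre, and a second electron transfer gives the samarium 3,4-diolate, which is protonated on work-up. The closest known reactions are the SmI2 pinacol cyclisation of keto aldehydes to cis diols and the low-valent titanium pinacol macrocyclisation of cembranoid keto aldehydes; titanium is excluded because it would deoxygenate the epoxide, whereas isolated epoxides, methyl esters, allylic silyl ethers and unactivated alkenes are inert to SmI2 in THF without HMPA. One ring is closed, the 14-membered carbocycle, in a 14-exo-trig mode (attack on the C4 carbonyl carbon with its oxygen outside the new ring), and slow addition at high dilution keeps ketyls of different molecules apart. C3 is controlled by the oxygen–samarium–oxygen bridge, which holds the two oxygens syn-clinal so that closure with the ring arms C2 and C5 gauche gives the cis 3,4-diol. C4 is controlled by the folding of the seco chain, which is biased by the C1 centre with its branched propanoate arm kept outside the forming ring and by the rigid trans epoxide and the 1,1-disubstituted alkene that pre-organise C7–C13. The step needs the 3R,4S pair with the epoxide untouched; chelation secures the C3/C4 relation only in part and the sense relative to C1 rests on conformational bias, so this is the riskiest point of the route, and an error at C3 is made repairable (see below). Partial closure of the samarium C3 alkoxide onto the C16 ester to give 31 directly would be harmless.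

**Step 19**
Reactants: 30 methyl (2S)-2-[(1R,3R,4S,7R,11S,12S)-7-[(tert-butyldimethylsilyl)oxy]-11,12-epoxy-3,4-dihydroxy-4,12-dimethyl-8-methylidenecyclotetradecyl]propanoate
Product: 31 (1R,3R,4S,7R,11S,12S,15S)-7-[(tert-butyldimethylsilyl)oxy]-11,12-epoxy-4-hydroxycembr-8(19)-en-16,3-olide
Conditions: 1,8-diazabicyclo[5.4.0]undec-7-ene (DBU, 0.5 equiv), 4 Å molecular sieves, toluene, 60 °C
Reagents that add atoms: none
Why: Base-catalysed intramolecular transesterification: the C3 hydroxyl attacks the C16 methyl ester (6-exo-trig), favoured over the seven-membered closure from the C4 hydroxyl; sieves take up methanol, no acid reaches the epoxide, and the base leaves C15 in its equatorial, thermodynamically preferred configuration.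

**Step 20**
Reactants: 31 (1R,3R,4S,7R,11S,12S,15S)-7-[(tert-butyldimethylsilyl)oxy]-11,12-epoxy-4-hydroxycembr-8(19)-en-16,3-olide
Product: 32 (1R,3R,4S,7R,11S,12S,15S)-11,12-epoxy-4,7-dihydroxycembr-8(19)-en-16,3-olide (target, CNP0262409.1)
Conditions: Bu4NF, AcOH, THF, rt
Reagents that add atoms: none
Why: Fluoride cleavage of the silyl ether; buffering with acetic acid keeps the medium from opening the lactone, and fluoride does not affect the epoxide or the tertiary alcohol.

## Compound list

1 | tert-butyl acetate | CC(=O)OC(C)(C)C | starting material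
2 | 2,3-dibromoprop-1-ene | C=C(Br)CBr | starting material
3 | lithium enolate of tert-butyl acetate (lithium 1-tert-butoxyethen-1-olate) | [Li+].[O-]C(=C)OC(C)(C)C | intermediate
4 | tert-butyl 4-bromopent-4-enoate | C=C(Br)CCC(=O)OC(C)(C)C | intermediate
5 | 4-bromopent-4-enal | C=C(Br)CCC=O | intermediate
6 | isopropenylmagnesium bromide (prop-1-en-2-ylmagnesium bromide) | C=C(C)[Mg]Br | starting material
7 | 6-bromo-2-methylhepta-1,6-dien-3-ol (racemic) | C=C(C)C(O)CCC(Br)=C | intermediate
8 | triethyl orthoacetate (1,1,1-triethoxyethane) | CC(OCC)(OCC)OCC | starting material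
9 | 6-bromo-3-[(1-ethoxyethenyl)oxy]-2-methylhepta-1,6-diene (mixed ketene acetal) | C=C(OCC)OC(CCC(Br)=C)C(C)=C | intermediate
10 | ethyl (4E)-8-bromo-4-methylnona-4,8-dienoate | CCOC(=O)CC/C(C)=C/CCC(Br)=C | intermediate
11 | (4E)-8-bromo-4-methylnona-4,8-dienal | O=CCC/C(C)=C/CCC(Br)=C | intermediate
12 | (triphenylphosphoranylidene)acetaldehyde | O=CC=P(c1ccccc1)(c1ccccc1)c1ccccc1 | starting material
13 | (2E,6E)-10-bromo-6-methylundeca-2,6,10-trienal | O=C/C=C/CC/C(C)=C/CCC(Br)=C | intermediate
14 | dimethyl malonate | COC(=O)CC(=O)OC | starting material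
15 | dimethyl 2-[(3R,6E)-10-bromo-6-methyl-1-oxoundeca-6,10-dien-3-yl]propanedioate | C=C(Br)CC/C=C(\C)CC[C@H](CC=O)C(C(=O)OC)C(=O)OC | intermediate
16 | dimethyl 2-[(3R,6E)-10-bromo-1-hydroxy-6-methylundeca-6,10-dien-3-yl]propanedioate | C=C(Br)CC/C=C(\C)CC[C@H](CCO)C(C(=O)OC)C(=O)OC | intermediate
17 | methyl (4R)-4-[(3E)-7-bromo-3-methylocta-3,7-dien-1-yl]-2-oxooxane-3-carboxylate (both C3 epimers) | C=C(Br)CC/C=C(\C)CC[C@@H]1CCOC(=O)C1C(=O)OC | intermediate
18 | (4R)-4-[(3E)-7-bromo-3-methylocta-3,7-dien-1-yl]oxan-2-one | C=C(Br)CC/C=C(\C)CC[C@@H]1CCOC(=O)C1 | intermediate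
19 | lithium (4R)-4-[(3E)-7-bromo-3-methylocta-3,7-dien-1-yl]-5,6-dihydro-4H-pyran-2-olate (lactone enolate) | [Li+].[O-]C1=C[C@H](CC/C(C)=C/CCC(Br)=C)CCO1 | intermediate
20 | (3S,4R)-4-[(3E)-7-bromo-3-methylocta-3,7-dien-1-yl]-3-methyloxan-2-one | C=C(Br)CC/C=C(\C)CC[C@@H]1CCOC(=O)[C@H]1C | intermediate
21 | potassium (2S,3R,6E)-10-bromo-3-(2-hydroxyethyl)-2,6-dimethylundeca-6,10-dienoate | C=C(Br)CC/C=C(\C)CC[C@H](CCO)[C@H](C)C(=O)[O-].[K+] | intermediate
22 | methyl (2S,3R,6E)-10-bromo-3-(2-hydroxyethyl)-2,6-dimethylundeca-6,10-dienoate | C=C(Br)CC/C=C(\C)CC[C@H](CCO)[C@H](C)C(=O)OC | intermediate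
23 | methyl (2S,3R,6E)-10-bromo-2,6-dimethyl-3-{2-[(triethylsilyl)oxy]ethyl}undeca-6,10-dienoate | C=C(Br)CC/C=C(\C)CC[C@H](CCO[Si](CC)(CC)CC)[C@H](C)C(=O)OC | intermediate
24 | 5-hydroxypentan-2-one | CC(=O)CCCO | starting material
25 | 4-oxopentanal | CC(=O)CCC=O | intermediate
26 | methyl (2S,3R,6E,11R)-11-hydroxy-2,6-dimethyl-10-methylidene-14-oxo-3-{2-[(triethylsilyl)oxy]ethyl}pentadec-6-enoate | CC(=O)CC[C@@H](O)C(=C)CC/C=C(\C)CC[C@H](CCO[Si](CC)(CC)CC)[C@H](C)C(=O)OC | intermediate
27 | methyl (2S,3R,6E,11R)-11-[(tert-butyldimethylsilyl)oxy]-2,6-dimethyl-10-methylidene-14-oxo-3-{2-[(triethylsilyl)oxy]ethyl}pentadec-6-enoate | CC(=O)CC[C@@H](O[Si](C)(C)C(C)(C)C)C(=C)CC/C=C(\C)CC[C@H](CCO[Si](CC)(CC)CC)[C@H](C)C(=O)OC | intermediate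
28 | methyl (2S,3R)-5-{(2S,3S)-3-[(4R)-4-[(tert-butyldimethylsilyl)oxy]-3-methylidene-7-oxooctyl]-2-methyloxiran-2-yl}-2-methyl-3-{2-[(triethylsilyl)oxy]ethyl}pentanoate | CC(=O)CC[C@@H](O[Si](C)(C)C(C)(C)C)C(=C)CC[C@@H]1O[C@@]1(C)CC[C@H](CCO[Si](CC)(CC)CC)[C@H](C)C(=O)OC | intermediate
29 | methyl (2S,3R)-5-{(2S,3S)-3-[(4R)-4-[(tert-butyldimethylsilyl)oxy]-3-methylidene-7-oxooctyl]-2-methyloxiran-2-yl}-2-methyl-3-(2-oxoethyl)pentanoate (seco keto aldehyde) | CC(=O)CC[C@@H](O[Si](C)(C)C(C)(C)C)C(=C)CC[C@@H]1O[C@@]1(C)CC[C@H](CC=O)[C@H](C)C(=O)OC | intermediate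
30 | methyl (2S)-2-[(1R,3R,4S,7R,11S,12S)-7-[(tert-butyldimethylsilyl)oxy]-11,12-epoxy-3,4-dihydroxy-4,12-dimethyl-8-methylidenecyclotetradecyl]propanoate (cembrane ring numbering) | C=C1CC[C@@H]2O[C@@]2(C)CC[C@@H]([C@H](C)C(=O)OC)C[C@@H](O)[C@@](C)(O)CC[C@H]1O[Si](C)(C)C(C)(C)C | intermediate
31 | (1R,3R,4S,7R,11S,12S,15S)-7-[(tert-butyldimethylsilyl)oxy]-11,12-epoxy-4-hydroxycembr-8(19)-en-16,3-olide | C=C1CC[C@@H]2O[C@@]2(C)CC[C@@H]2C[C@@H](OC(=O)[C@H]2C)[C@@](C)(O)CC[C@H]1O[Si](C)(C)C(C)(C)C | intermediate
32 | (1R,3R,4S,7R,11S,12S,15S)-11,12-epoxy-4,7-dihydroxycembr-8(19)-en-16,3-olide (CNP0262409.1) | C=C1CC[C@@H]2O[C@@]2(C)CC[C@@H]2C[C@@H](OC(=O)[C@H]2C)[C@@](C)(O)CC[C@H]1O | target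

## Step count and least certain steps

Total: 20 steps. Longest linear sequence: 19 steps (steps 1–12 and 14–20; step 13 is a one-step side branch).

**Step 18 (key step).** The ketyl may add to the ketone without enough facial discrimination, so that the C3 hydroxyl ends up trans to the C4 hydroxyl. The slow 14-membered closure may also lose out to simple reduction of the aldehyde. The reason is that the samarium bridge fixes only the mutual position of the two oxygens, and a large ring can accommodate the two ring arms gauche or anti. The fallback sets out from 29 and comes back at 30. The coupling is run as above and the crude diols, which would then contain the C3-epimeric diol F1, are oxidised at once at the secondary C3 hydroxyl with Dess–Martin periodinane (NaHCO3, CH2Cl2, 0 °C) to the 3-oxo-4-hydroxy macrocycle F2. Reduction with Zn(BH4)2 in Et2O at −20 °C passes through the zinc chelate of the C3 carbonyl and the C4 hydroxyl, hydride enters from the side of the C4 methyl group, and the cis diol 30 results. This repairs C3 relative to C4. A wrong configuration at C4 is not repaired, and that diastereomer would have to be separated at the ketone stage.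

**Step 14.** Facial control by the chromium-bound ligand may be incomplete with a small, flexible aldehyde, and no neighbouring stereocentre helps, so C7 epimers that are hard to separate may form. The fallback sets out from 23 and comes back at 27.
- Compound 23 is coupled with pent-4-enal under ligand-free CrCl2/NiCl2 (cat.) conditions in DMF to give the C7-epimeric dienyl alcohols F3.
- Dess–Martin oxidation gives the α-methylene ketone F4.
- Corey–Bakshi–Shibata reduction with (S)-1-methyl-3,3-diphenyl-tetrahydro-1H,3H-pyrrolo[1,2-c][1,3,2]oxazaborole and catecholborane in toluene at −78 °C treats the alkenyl group as the large substituent and gives the 7R alcohol F5.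
- t-BuMe2SiCl and imidazole give the silyl ether F6.
- Wacker oxidation (PdCl2 cat., CuCl, O2, DMF/H2O) of the only monosubstituted alkene installs the C4 methyl ketone of 27.

**Step 17.** The desilylative oxidation may stall, or chloride and adventitious HCl from the chlorosulfonium salt may open the trisubstituted epoxide before the base is added. The fallback sets out from 28 and comes back at 29. HF·pyridine buffered with excess pyridine in THF at 0 °C removes the primary triethylsilyl group selectively to give the hydroxy ester F7, which is oxidised without storage by Dess–Martin periodinane with NaHCO3 to 29.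

**Step 7.** With an unbranched aliphatic enal the iminium turnover is slow, so uncatalysed addition and aldol condensation can erode the enantiomeric purity at C1, and every later reagent-controlled step would then produce diastereomers. The fallback sets out from 11 and comes back at 18.
- Horner–Wadsworth–Emmons reaction of 11 with diethyl [2-(4-benzyl-2-oxo-1,3-oxazolidin-3-yl)-2-oxoethyl]phosphonate (the enantiomer that delivers the drawn C1 configuration of F9; LiCl, i-Pr2NEt, MeCN) gives the (E)-enoyl imide F8.
- CH2=CHMgBr with CuBr·SMe2 (THF/Me2S, −78 → −20 °C) adds the vinyl group (C2, C3) to C1 of the magnesium-chelated imide from the face away from the benzyl group, giving the 3-vinyl imide F9.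
- 9-BBN hydroborates only the vinyl group. Oxidative work-up (NaOH, H2O2) and acidification close the C3 hydroxyl onto the acyl carbon, release the oxazolidinone and give 18.

**Step 19.** Acyl transfer to the hindered secondary C3 hydroxyl next to the quaternary C4 may be slow under mild base, and forcing the conditions invites transannular opening of the epoxide. The fallback sets out from 30 and comes back at 31. LiOH in THF/H2O hydrolyses the methyl ester, and careful acidification to pH 5 gives the dihydroxy acid F10. Carbodiimide lactonisation (N-(3-dimethylaminopropyl)-N'-ethylcarbodiimide hydrochloride, 4-(dimethylamino)pyridine, CH2Cl2, 0 °C) then acylates the C3 hydroxyl to give 31.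

## Further compounds

F1 | step 18 | methyl (2S)-2-[(1R,3S,4S,7R,11S,12S)-7-[(tert-butyldimethylsilyl)oxy]-11,12-epoxy-3,4-dihydroxy-4,12-dimethyl-8-methylidenecyclotetradecyl]propanoate (C3 epimer of 30) | C=C1CC[C@@H]2O[C@@]2(C)CC[C@@H]([C@H](C)C(=O)OC)C[C@H](O)[C@@](C)(O)CC[C@H]1O[Si](C)(C)C(C)(C)C
F2 | step 18 | methyl (2S)-2-[(1R,4S,7R,11S,12S)-7-[(tert-butyldimethylsilyl)oxy]-11,12-epoxy-4-hydroxy-4,12-dimethyl-8-methylidene-3-oxocyclotetradecyl]propanoate | C=C1CC[C@@H]2O[C@@]2(C)CC[C@@H]([C@H](C)C(=O)OC)CC(=O)[C@@](C)(O)CC[C@H]1O[Si](C)(C)C(C)(C)C
F3 | step 14 | methyl (2S,3R,6E)-11-hydroxy-2,6-dimethyl-10-methylidene-3-{2-[(triethylsilyl)oxy]ethyl}pentadeca-6,14-dienoate (both C11 epimers) | C=CCCC(O)C(=C)CC/C=C(\C)CC[C@H](CCO[Si](CC)(CC)CC)[C@H](C)C(=O)OC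
F4 | step 14 | methyl (2S,3R,6E)-2,6-dimethyl-10-methylidene-11-oxo-3-{2-[(triethylsilyl)oxy]ethyl}pentadeca-6,14-dienoate | C=CCCC(=O)C(=C)CC/C=C(\C)CC[C@H](CCO[Si](CC)(CC)CC)[C@H](C)C(=O)OC
F5 | step 14 | methyl (2S,3R,6E,11R)-11-hydroxy-2,6-dimethyl-10-methylidene-3-{2-[(triethylsilyl)oxy]ethyl}pentadeca-6,14-dienoate | C=CCC[C@@H](O)C(=C)CC/C=C(\C)CC[C@H](CCO[Si](CC)(CC)CC)[C@H](C)C(=O)OC
F6 | step 14 | methyl (2S,3R,6E,11R)-11-[(tert-butyldimethylsilyl)oxy]-2,6-dimethyl-10-methylidene-3-{2-[(triethylsilyl)oxy]ethyl}pentadeca-6,14-dienoate | C=CCC[C@@H](O[Si](C)(C)C(C)(C)C)C(=C)CC/C=C(\C)CC[C@H](CCO[Si](CC)(CC)CC)[C@H](C)C(=O)OC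
F7 | step 17 | methyl (2S,3R)-5-{(2S,3S)-3-[(4R)-4-[(tert-butyldimethylsilyl)oxy]-3-methylidene-7-oxooctyl]-2-methyloxiran-2-yl}-3-(2-hydroxyethyl)-2-methylpentanoate | CC(=O)CC[C@@H](O[Si](C)(C)C(C)(C)C)C(=C)CC[C@@H]1O[C@@]1(C)CC[C@H](CCO)[C@H](C)C(=O)OC
F8 | step 7 | 4-benzyl-3-[(2E,6E)-10-bromo-6-methylundeca-2,6,10-trienoyl]-1,3-oxazolidin-2-one (hand of the auxiliary not drawn here or in F9) | O=C1OCC(Cc2ccccc2)N1C(=O)/C=C/CC/C(C)=C/CCC(Br)=C
F9 | step 7 | 4-benzyl-3-[(3S,6E)-10-bromo-3-ethenyl-6-methylundeca-6,10-dienoyl]-1,3-oxazolidin-2-one | O=C1OCC(Cc2ccccc2)N1C(=O)C[C@@H](C=C)CC/C(C)=C/CCC(Br)=C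
F10 | step 19 | (2S)-2-[(1R,3R,4S,7R,11S,12S)-7-[(tert-butyldimethylsilyl)oxy]-11,12-epoxy-3,4-dihydroxy-4,12-dimethyl-8-methylidenecyclotetradecyl]propanoic acid | C=C1CC[C@@H]2O[C@@]2(C)CC[C@@H]([C@H](C)C(=O)O)C[C@@H](O)[C@@](C)(O)CC[C@H]1O[Si](C)(C)C(C)(C)C
A1 | alternative 1 | 16-membered macrolide with iodomethyl group on C3, (E)-2-methyl enoate C1=C15, free C4 hydroxyl, C7 silyl ether, C8 methylene and 11,12-epoxide | IC[C@H]1OC(=O)/C(C)=C/CC[C@]2(C)O[C@H]2CCC(=C)[C@H](O[Si](C)(C)C(C)(C)C)CC[C@]1(C)O
A2 | alternative 1 | (1R,3R,4S,7R,11S,12S,15S)-7-[(tert-butyldimethylsilyl)oxy]-11,12-epoxy-4-hydroxycembr-8(19)-en-16,3-olide (identical with 31) | C=C1CC[C@@H]2O[C@@]2(C)CC[C@@H]2C[C@@H](OC(=O)[C@H]2C)[C@@](C)(O)CC[C@H]1O[Si](C)(C)C(C)(C)C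
A3 | alternative 2 | seco δ-lactone with vinyl group on C1, 7,8-epoxide and (E)-alkenyl iodide at C12 | C/C(I)=C\CC[C@@]1(C)O[C@@H]1CC[C@](C)(O)[C@H]1C[C@@H](C=C)[C@H](C)C(=O)O1
A4 | alternative 2 | macrocyclic (11E)-alkene lactone with 7,8-epoxide and C4 hydroxyl | C/C1=C\CC[C@@]2(C)O[C@@H]2CC[C@](C)(O)[C@H]2C[C@@H](CC1)[C@H](C)C(=O)O2
A5 | alternative 3 | seco δ-lactone with C8 keto C9 phenylsulfonyl unit, C7 silyl ether and tertiary allylic methyl carbonate at C12 | C=CC(C)(OC(=O)OC)CC[C@@H]1C[C@@H](OC(=O)[C@H]1C)[C@@](C)(O)CC[C@@H](O[Si](C)(C)C(C)(C)C)C(=O)CS(=O)(=O)c1ccccc1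
A6 | alternative 3 | macrocyclic β-keto sulfone lactone with (11E)-alkene, C4 hydroxyl and C7 silyl ether | O=C1[C@@H](S(=O)(=O)c2ccccc2)C/C=C(C)/CC[C@@H]2C[C@@H](OC(=O)[C@H]2C)[C@@](C)(O)CC[C@H]1O[Si](C)(C)C(C)(C)C
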